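**Strategy.** The chromanone ring (O1, C2, C3, C4, C4a, C8a) is not closed as such. C3, already carrying ring B, is inserted as an arylchlorocarbene into the furan C2=C3 enol-ether bond of a 3-silyloxybenzofuran, so the furan ring grows to the pyranone ring and both halves are joined in one operation, giving an isoflavone. The step exploits the O1–CH=C(O–) unit of ring C, which maps onto O1–C2 and C4=O flanking C3. The precursors are silyl enol ether 3 of a phloroglucinol-derived benzofuranone and chlorodiazirine 11. C3 is then set by transfer-hydrogenative dynamic kinetic resolution, both prenyl groups are added after the carbene step, and C4 is reoxidised.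

Key step: step 7

**Remarks on the chemistry.**
- The stereocentre of the target is (3S) (priorities C4 > C2 > C1' > H).
- Chromanone numbering is used throughout, with ring B primed.
- Compounds 1 and 4 and all reagents are taken as commercially available.
- The sense of induction in step 9 is assigned from the Noyori–Ikariya model for aryl ketones.
- Prenyl groups are kept out of the carbene step because a free arylchlorocarbene would cyclopropanate them.

**Route**

Step 1
Reactants: 1 4,6-dihydroxy-1-benzofuran-3(2H)-one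
Product: 2 4,6-bis(methoxymethoxy)-1-benzofuran-3(2H)-one
Conditions: MOMCl, K2CO3, acetone, reflux
Reagents that add atoms: chloromethyl methyl ether, COCCl
Why: Williamson-type O-alkylation (MOM protection) of both phenoxides, which are far more nucleophilic than the ketone enolate, should leave the C2 methylene untouched.

Step 2
Reactants: 2 4,6-bis(methoxymethoxy)-1-benzofuran-3(2H)-one
Product: 3 {[4,6-bis(methoxymethoxy)-1-benzofuran-3-yl]oxy}(tert-butyl)dimethylsilane
Conditions: KN(SiMe3)2, THF, −78 °C; then TBSCl, −78 °C to rt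
Reagents that add atoms: tert-butyldimethylsilyl chloride, CC(C)(C)[Si](C)(C)Cl
Why: Silyl enol ether formation by O-silylation of the potassium enolate should be clean because the hard silicon electrophile goes to oxygen and the product is an aromatic benzofuran.

Step 3
Reactants: 4 5-bromo-2-hydroxy-4-methoxybenzaldehyde
Product: 6 5-bromo-2-hydroxy-4-methoxybenzonitrile, via aldoxime 5 (not isolated)
Conditions: NH2OH·HCl, HCO2Na, HCO2H, 100 °C
Reagents that add atoms: hydroxylamine hydrochloride, NO.Cl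
Why: One-pot oximation and formic acid-mediated dehydration (aldehyde-to-nitrile conversion) is a standard route to salicylonitriles and leaves the aryl bromide and methyl ether alone.

Step 4
Reactants: 6 5-bromo-2-hydroxy-4-methoxybenzonitrile
Product: 7 5-bromo-4-methoxy-2-[(triisopropylsilyl)oxy]benzonitrile
Conditions: TIPSCl, imidazole, DMF, rt
Reagents that add atoms: triisopropylsilyl chloride, CC(C)[Si](Cl)(C(C)C)C(C)C
Why: Imidazole-promoted silylation of the acidic phenol gives a silyl ether that has no C–H next to oxygen for a neighbouring carbene to insert into and that should survive hypochlorite, organolithium and formic acid conditions.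

Step 5
Reactants: 7 5-bromo-4-methoxy-2-[(triisopropylsilyl)oxy]benzonitrile
Product: 9 5-bromo-4-methoxy-2-[(triisopropylsilyl)oxy]benzamidinium chloride, via lithium bis(silyl)amidinate 8 (not isolated)
Conditions: LiN(SiMe3)2, THF, 0 °C to rt; then HCl in dioxane, 0 °C
Reagents that add atoms: lithium bis(trimethylsilyl)amide, [Li]N([Si](C)(C)C)[Si](C)(C)C; hydrogen chloride, Cl
Why: Addition of the silylamide to the nitrile followed by N-desilylation and protonation is the standard amidine synthesis, and the amide base should not exchange the aryl bromide.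

Step 6
Reactants: 9 5-bromo-4-methoxy-2-[(triisopropylsilyl)oxy]benzamidinium chloride
Product: 11 3-{5-bromo-4-methoxy-2-[(triisopropylsilyl)oxy]phenyl}-3-chloro-3H-diazirine, via dichloroamidine 10 (not isolated)
Conditions: aqueous NaOCl, LiCl, DMSO/pentane, 0 °C to rt, product kept cold in the dark
Reagents that add atoms: sodium hypochlorite, [Na+].[O-]Cl
Why: Graham oxidation (N-chlorination, ring closure to the diazirine and chloride return to carbon) is the established route to 3-aryl-3-chlorodiazirines, including electron-rich alkoxyaryl ones.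

Step 7
Reactants: 3 {[4,6-bis(methoxymethoxy)-1-benzofuran-3-yl]oxy}(tert-butyl)dimethylsilane; 11 3-{5-bromo-4-methoxy-2-[(triisopropylsilyl)oxy]phenyl}-3-chloro-3H-diazirine
Product: 15 3-{5-bromo-4-methoxy-2-[(triisopropylsilyl)oxy]phenyl}-5,7-bis(methoxymethoxy)-4H-chromen-4-one, via arylchlorocarbene 12 (not isolated), via chlorocyclopropane 13 (not isolated), via silyloxychromenylium chloride 14 (not isolated)
Conditions: 11 (excess), Na2CO3, MeCN, 50 °C, dark
Reagents that add atoms: none
Why: Proposed new method: thermolysis of 11 releases N2 and the singlet arylchlorocarbene 12, which adds to the electron-rich furan C2=C3 bond of 3 (cheletropic [2+1] addition, three-membered ring of 13); ionisation of the C–Cl bond with disrotatory two-electron electrocyclic opening of the ring-fusion bond then turns the furan ring into the six-membered 4-silyloxychromenylium ring of 14 (ring expansion, no cyclisation event), and chloride removes the silyl group to give the chromone. The closest known reaction types are the Ciamician–Dennstedt-type insertion of arylchlorodiazirine-derived carbenes into indoles, pyrroles and indenes and the dihalocarbene one-carbon ring expansion of cyclic silyl enol ethers to 2-haloenones. No stereocentre is created, since those of 13 vanish on ring opening. Regiochemistry follows from connectivity: the carbene carbon must end between the former furan C2 (now O1–CH=) and the former furan C3 (now C4=O), so it becomes C3 carrying ring B. The step needs the enol ether to be the only reactive π bond and the carbene to have no fast intramolecular exit; this is secured by keeping prenyl groups out (aryl bromide as place-holder) and by the silyl group on the 2'-oxygen.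

Step 8
Reactants: 15 3-{5-bromo-4-methoxy-2-[(triisopropylsilyl)oxy]phenyl}-5,7-bis(methoxymethoxy)-4H-chromen-4-one
Product: 16 3-{4-methoxy-5-(3-methylbut-2-en-1-yl)-2-[(triisopropylsilyl)oxy]phenyl}-5,7-bis(methoxymethoxy)-4H-chromen-4-one
Conditions: tributyl(prenyl)stannane, Pd(PPh3)4 (zerovalent palladium), DMF, 95 °C
Reagents that add atoms: tributyl(3-methylbut-2-en-1-yl)stannane, CCCC[Sn](CCCC)(CCCC)CC=C(C)C
Why: Stille cross-coupling of the aryl bromide with the prenylstannane should give the linear prenyl arene under fluoride-free conditions that spare the silyl ether.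

Step 9
Reactants: 16 3-{4-methoxy-5-(3-methylbut-2-en-1-yl)-2-[(triisopropylsilyl)oxy]phenyl}-5,7-bis(methoxymethoxy)-4H-chromen-4-one
Product: 18 (3S,4S)-3-{4-methoxy-5-(3-methylbut-2-en-1-yl)-2-[(triisopropylsilyl)oxy]phenyl}-5,7-bis(methoxymethoxy)-3,4-dihydro-2H-chromen-4-ol (cis), via racemic isoflavanone 17 (not isolated)
Conditions: RuCl[(S,S)-TsDPEN](p-cymene) (cat.), HCO2H/Et3N, EtOAc, 40 °C
Reagents that add atoms: none
Why: Noyori–Ikariya asymmetric transfer hydrogenation with dynamic kinetic resolution: conjugate reduction gives ketone 17, whose enantiomers interconvert through the enol under Et3N, while the (S,S)-catalyst should reduce only the (3S)-ketone on the C4 face anti to the C3 aryl group (aryl/arene CH–π control gives 4S, anti attack gives cis and hence 3S), the prenyl alkene being inert.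

Step 10
Reactants: 18 (3S,4S)-3-{4-methoxy-5-(3-methylbut-2-en-1-yl)-2-[(triisopropylsilyl)oxy]phenyl}-5,7-bis(methoxymethoxy)-3,4-dihydro-2H-chromen-4-ol
Product: 20 (3S,4S)-3-{4-methoxy-5-(3-methylbut-2-en-1-yl)-2-[(triisopropylsilyl)oxy]phenyl}-5,7-bis(methoxymethoxy)-6-(3-methylbut-2-en-1-yl)-3,4-dihydro-2H-chromen-4-ol, via dilithio species 19 (not isolated)
Conditions: n-BuLi (2.4 equiv), TMEDA, THF, −78 to −10 °C; CuBr·SMe2 (cat.), prenyl bromide, −78 °C to rt; aqueous work-up
Reagents that add atoms: 1-bromo-3-methylbut-2-ene, CC(C)=CCBr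
Why: Directed ortho-metalation: after deprotonation of the hydroxyl, C6–H between the two MOM ethers is the kinetically most acidic aryl C–H (double chelation), and copper-catalysed SN2 allylation of the aryllithium should give the linear prenyl group without touching C3 or C4.

Step 11
Reactants: 20 (3S,4S)-3-{4-methoxy-5-(3-methylbut-2-en-1-yl)-2-[(triisopropylsilyl)oxy]phenyl}-5,7-bis(methoxymethoxy)-6-(3-methylbut-2-en-1-yl)-3,4-dihydro-2H-chromen-4-ol
Product: 21 (3S)-3-{4-methoxy-5-(3-methylbut-2-en-1-yl)-2-[(triisopropylsilyl)oxy]phenyl}-5,7-bis(methoxymethoxy)-6-(3-methylbut-2-en-1-yl)-2,3-dihydro-4H-chromen-4-one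
Conditions: Dess–Martin periodinane, NaHCO3, CH2Cl2, 0 °C to rt
Reagents that add atoms: none
Why: Dess–Martin oxidation of the benzylic alcohol under buffered, non-basic conditions should give the ketone without enolisation at C3, so the (3S) centre set in step 9 is kept.

Step 12
Reactants: 21 (3S)-3-{4-methoxy-5-(3-methylbut-2-en-1-yl)-2-[(triisopropylsilyl)oxy]phenyl}-5,7-bis(methoxymethoxy)-6-(3-methylbut-2-en-1-yl)-2,3-dihydro-4H-chromen-4-one
Product: 23 (3S)-5,7-dihydroxy-3-[2-hydroxy-4-methoxy-5-(3-methylbut-2-en-1-yl)phenyl]-6-(3-methylbut-2-en-1-yl)-2,3-dihydro-4H-chromen-4-one, via silyl-protected diphenol 22 (not isolated)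
Conditions: 3 M HCl, MeOH/THF, rt; then concentration, Bu4NF/AcOH (1:1), THF, 0 °C
Reagents that add atoms: none
Why: Acid-catalysed acetal exchange removes both MOM ethers while the 2'-oxygen is still silylated (so the 2'-OH cannot add to C4 under acid), and acetic acid-buffered fluoride desilylation then frees the last phenol without base-mediated enolisation at C3.

**Compound list**

1 | 4,6-dihydroxy-1-benzofuran-3(2H)-one | O=C1COc2cc(O)cc(O)c12 | starting material
2 | 4,6-bis(methoxymethoxy)-1-benzofuran-3(2H)-one | O=C1COc2cc(OCOC)cc(OCOC)c12 | intermediate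
3 | {[4,6-bis(methoxymethoxy)-1-benzofuran-3-yl]oxy}(tert-butyl)dimethylsilane | CC(C)(C)[Si](C)(C)Oc1coc2cc(OCOC)cc(OCOC)c12 | intermediate
4 | 5-bromo-2-hydroxy-4-methoxybenzaldehyde | O=Cc1cc(Br)c(OC)cc1O | starting material
5 | (E)-5-bromo-2-hydroxy-4-methoxybenzaldehyde oxime | O/N=C/c1cc(Br)c(OC)cc1O | intermediate
6 | 5-bromo-2-hydroxy-4-methoxybenzonitrile | N#Cc1cc(Br)c(OC)cc1O | intermediate
7 | 5-bromo-4-methoxy-2-[(triisopropylsilyl)oxy]benzonitrile | N#Cc1cc(Br)c(OC)cc1O[Si](C(C)C)(C(C)C)C(C)C | intermediate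
8 | lithium N,N'-bis(trimethylsilyl)-5-bromo-4-methoxy-2-[(triisopropylsilyl)oxy]benzamidinate | [Li]N([Si](C)(C)C)C(=N[Si](C)(C)C)c1cc(Br)c(OC)cc1O[Si](C(C)C)(C(C)C)C(C)C | intermediate
9 | 5-bromo-4-methoxy-2-[(triisopropylsilyl)oxy]benzamidinium chloride | [Cl-].NC(=[NH2+])c1cc(Br)c(OC)cc1O[Si](C(C)C)(C(C)C)C(C)C | intermediate
10 | N,N'-dichloro-5-bromo-4-methoxy-2-[(triisopropylsilyl)oxy]benzamidine | ClNC(=NCl)c1cc(Br)c(OC)cc1O[Si](C(C)C)(C(C)C)C(C)C | intermediate
11 | 3-{5-bromo-4-methoxy-2-[(triisopropylsilyl)oxy]phenyl}-3-chloro-3H-diazirine | ClC1(N=N1)c1cc(Br)c(OC)cc1O[Si](C(C)C)(C(C)C)C(C)C | intermediate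
12 | {5-bromo-4-methoxy-2-[(triisopropylsilyl)oxy]phenyl}chlorocarbene | Cl[C]c1cc(Br)c(OC)cc1O[Si](C(C)C)(C(C)C)C(C)C | intermediate
13 | 1-{5-bromo-4-methoxy-2-[(triisopropylsilyl)oxy]phenyl}-6b-[(tert-butyldimethylsilyl)oxy]-1-chloro-4,6-bis(methoxymethoxy)-1a,6b-dihydro-1H-cyclopropa[b][1]benzofuran (racemic, mixture of isomers at C1) | CC(C)(C)[Si](C)(C)OC12c3c(OCOC)cc(OCOC)cc3OC1C2(Cl)c1cc(Br)c(OC)cc1O[Si](C(C)C)(C(C)C)C(C)C | intermediate
14 | 3-{5-bromo-4-methoxy-2-[(triisopropylsilyl)oxy]phenyl}-4-[(tert-butyldimethylsilyl)oxy]-5,7-bis(methoxymethoxy)chromenylium chloride | [Cl-].CC(C)(C)[Si](C)(C)Oc1c(-c2cc(Br)c(OC)cc2O[Si](C(C)C)(C(C)C)C(C)C)c[o+]c2cc(OCOC)cc(OCOC)c12 | intermediate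
15 | 3-{5-bromo-4-methoxy-2-[(triisopropylsilyl)oxy]phenyl}-5,7-bis(methoxymethoxy)-4H-chromen-4-one | COCOc1cc(OCOC)c2c(c1)occ(-c1cc(Br)c(OC)cc1O[Si](C(C)C)(C(C)C)C(C)C)c2=O | intermediate
16 | 3-{4-methoxy-5-(3-methylbut-2-en-1-yl)-2-[(triisopropylsilyl)oxy]phenyl}-5,7-bis(methoxymethoxy)-4H-chromen-4-one | COCOc1cc(OCOC)c2c(c1)occ(-c1cc(CC=C(C)C)c(OC)cc1O[Si](C(C)C)(C(C)C)C(C)C)c2=O | intermediate
17 | rac-3-{4-methoxy-5-(3-methylbut-2-en-1-yl)-2-[(triisopropylsilyl)oxy]phenyl}-5,7-bis(methoxymethoxy)-2,3-dihydro-4H-chromen-4-one | COCOc1cc(OCOC)c2c(c1)OCC(c1cc(CC=C(C)C)c(OC)cc1O[Si](C(C)C)(C(C)C)C(C)C)C2=O | intermediate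
18 | (3S,4S)-3-{4-methoxy-5-(3-methylbut-2-en-1-yl)-2-[(triisopropylsilyl)oxy]phenyl}-5,7-bis(methoxymethoxy)-3,4-dihydro-2H-chromen-4-ol | O[C@H]1[C@@H](c2cc(CC=C(C)C)c(OC)cc2O[Si](C(C)C)(C(C)C)C(C)C)COc2cc(OCOC)cc(OCOC)c12 | intermediate
19 | lithium (3S,4S)-6-lithio-3-{4-methoxy-5-(3-methylbut-2-en-1-yl)-2-[(triisopropylsilyl)oxy]phenyl}-5,7-bis(methoxymethoxy)-3,4-dihydro-2H-chromen-4-olate | [Li]O[C@H]1[C@@H](c2cc(CC=C(C)C)c(OC)cc2O[Si](C(C)C)(C(C)C)C(C)C)COc2cc(OCOC)c([Li])c(OCOC)c12 | intermediate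
20 | (3S,4S)-3-{4-methoxy-5-(3-methylbut-2-en-1-yl)-2-[(triisopropylsilyl)oxy]phenyl}-5,7-bis(methoxymethoxy)-6-(3-methylbut-2-en-1-yl)-3,4-dihydro-2H-chromen-4-ol | O[C@H]1[C@@H](c2cc(CC=C(C)C)c(OC)cc2O[Si](C(C)C)(C(C)C)C(C)C)COc2cc(OCOC)c(CC=C(C)C)c(OCOC)c12 | intermediate
21 | (3S)-3-{4-methoxy-5-(3-methylbut-2-en-1-yl)-2-[(triisopropylsilyl)oxy]phenyl}-5,7-bis(methoxymethoxy)-6-(3-methylbut-2-en-1-yl)-2,3-dihydro-4H-chromen-4-one | O=C1[C@@H](c2cc(CC=C(C)C)c(OC)cc2O[Si](C(C)C)(C(C)C)C(C)C)COc2cc(OCOC)c(CC=C(C)C)c(OCOC)c12 | intermediate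
22 | (3S)-5,7-dihydroxy-3-{4-methoxy-5-(3-methylbut-2-en-1-yl)-2-[(triisopropylsilyl)oxy]phenyl}-6-(3-methylbut-2-en-1-yl)-2,3-dihydro-4H-chromen-4-one | O=C1[C@@H](c2cc(CC=C(C)C)c(OC)cc2O[Si](C(C)C)(C(C)C)C(C)C)COc2cc(O)c(CC=C(C)C)c(O)c12 | intermediate
23 | (3S)-5,7-dihydroxy-3-[2-hydroxy-4-methoxy-5-(3-methylbut-2-en-1-yl)phenyl]-6-(3-methylbut-2-en-1-yl)-2,3-dihydro-4H-chromen-4-one | COc1cc(O)c([C@H]2COc3cc(O)c(CC=C(C)C)c(O)c3C2=O)cc1CC=C(C)C | target

**Step count.** Total: 12 steps. Longest linear sequence: 10 steps (from 4: steps 3–12); the ring A branch (steps 1 and 2) joins at step 7.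

**Steps most likely to fail**

1. Step 7 (bears the label "Proposed new method:"). The carbene may be consumed by dimerisation, azine formation with unreacted diazirine or attack at the MOM oxygens faster than it adds to the aromatic enol ether. The cyclopropane isomer with chloride on the convex face may also ionise only slowly. Fallback by known chemistry, setting out from 3: dibromocarbene (CHBr3, KOt-Bu, pentane, −20 °C to rt) effects the classical dihalocarbene one-carbon ring expansion of the silyl enol ether to 3-bromo-5,7-bis(methoxymethoxy)-4H-chromen-4-one F1, so the pyranone ring still grows out of the furan ring. For ring B, commercial 4-bromo-3-methoxyphenol (COc1cc(O)ccc1Br) is iodinated with N-iodosuccinimide ortho to the hydroxyl and para to the methoxy group to give 4-bromo-2-iodo-5-methoxyphenol F2. Silylation (TIPSCl, imidazole) gives (4-bromo-2-iodo-5-methoxyphenoxy)triisopropylsilane F3. Selective iodine–magnesium exchange (i-PrMgCl·LiCl, −20 °C) and transmetalation with ZnCl2 give {5-bromo-4-methoxy-2-[(triisopropylsilyl)oxy]phenyl}zinc chloride F4. Negishi coupling of F4 with F1 (Pd(PPh3)4, THF) at the activated C3–Br bond comes back to the route at 15.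

2. Step 10. Lithiation may occur at C8 (between the 7-MOM ether and O1) or at the benzylic/allylic CH2 of the ring B prenyl group instead of C6, and allylation may partly take the SN2' course. Fallback setting out from 15: brief treatment with dilute HCl in MeOH at 0 °C cleaves the MOM ether peri to the carbonyl first and gives 3-{5-bromo-4-methoxy-2-[(triisopropylsilyl)oxy]phenyl}-5-hydroxy-7-(methoxymethoxy)-4H-chromen-4-one F5. Iodination directed by the chelated 5-hydroxyl (BnMe3N·ICl2, CaCO3, CH2Cl2/MeOH) gives the 6-iodo compound F6. Double Stille coupling with tributyl(prenyl)stannane (Pd(PPh3)4, DMF) at C6–I and C5'–Br gives 5-hydroxy-3-{4-methoxy-5-(3-methylbut-2-en-1-yl)-2-[(triisopropylsilyl)oxy]phenyl}-7-(methoxymethoxy)-6-(3-methylbut-2-en-1-yl)-4H-chromen-4-one F7. Re-protection (MOMCl, NaH, DMF) gives the 5,7-bis(methoxymethoxy) isoflavone F8. Transfer hydrogenation of F8 under the conditions of step 9 comes back to the route at 20.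

3. Step 9. The ketone, flanked by the 5-MOM ether and the ortho-silyloxyaryl group, may be reduced too slowly for racemisation and reduction to stay coupled, which would erode the cis selectivity and the enantiomeric purity. Fallback setting out from 16: LiBH(s-Bu)3 (excess, THF, −78 to 0 °C) performs conjugate and then carbonyl reduction anti to the aryl group to give rac-cis-3-{4-methoxy-5-(3-methylbut-2-en-1-yl)-2-[(triisopropylsilyl)oxy]phenyl}-5,7-bis(methoxymethoxy)-3,4-dihydro-2H-chromen-4-ol F9. Esterification with (S)-O-acetylmandelic acid (DCC, DMAP) and chromatographic separation of the diastereomers give the (3S,4S)-chroman-4-yl (2S)-2-acetoxy-2-phenylacetate F10. Saponification (LiOH, THF/H2O) comes back to the route at 18.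

**Further compounds**

F1 | step 7 | 3-bromo-5,7-bis(methoxymethoxy)-4H-chromen-4-one | COCOc1cc(OCOC)c2c(c1)occ(Br)c2=O
F2 | step 7 | 4-bromo-2-iodo-5-methoxyphenol | COc1cc(O)c(I)cc1Br
F3 | step 7 | (4-bromo-2-iodo-5-methoxyphenoxy)triisopropylsilane | COc1cc(O[Si](C(C)C)(C(C)C)C(C)C)c(I)cc1Br
F4 | step 7 | {5-bromo-4-methoxy-2-[(triisopropylsilyl)oxy]phenyl}zinc chloride | COc1cc(O[Si](C(C)C)(C(C)C)C(C)C)c([Zn]Cl)cc1Br
F5 | step 10 | 3-{5-bromo-4-methoxy-2-[(triisopropylsilyl)oxy]phenyl}-5-hydroxy-7-(methoxymethoxy)-4H-chromen-4-one | COCOc1cc(O)c2c(c1)occ(-c1cc(Br)c(OC)cc1O[Si](C(C)C)(C(C)C)C(C)C)c2=O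
F6 | step 10 | 3-{5-bromo-4-methoxy-2-[(triisopropylsilyl)oxy]phenyl}-5-hydroxy-6-iodo-7-(methoxymethoxy)-4H-chromen-4-one | COCOc1cc2occ(-c3cc(Br)c(OC)cc3O[Si](C(C)C)(C(C)C)C(C)C)c(=O)c2c(O)c1I
F7 | step 10 | 5-hydroxy-3-{4-methoxy-5-(3-methylbut-2-en-1-yl)-2-[(triisopropylsilyl)oxy]phenyl}-7-(methoxymethoxy)-6-(3-methylbut-2-en-1-yl)-4H-chromen-4-one | COCOc1cc2occ(-c3cc(CC=C(C)C)c(OC)cc3O[Si](C(C)C)(C(C)C)C(C)C)c(=O)c2c(O)c1CC=C(C)C
F8 | step 10 | 3-{4-methoxy-5-(3-methylbut-2-en-1-yl)-2-[(triisopropylsilyl)oxy]phenyl}-5,7-bis(methoxymethoxy)-6-(3-methylbut-2-en-1-yl)-4H-chromen-4-one | COCOc1cc2occ(-c3cc(CC=C(C)C)c(OC)cc3O[Si](C(C)C)(C(C)C)C(C)C)c(=O)c2c(OCOC)c1CC=C(C)C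
F9 | step 9 | rac-cis-3-{4-methoxy-5-(3-methylbut-2-en-1-yl)-2-[(triisopropylsilyl)oxy]phenyl}-5,7-bis(methoxymethoxy)-3,4-dihydro-2H-chromen-4-ol (racemate, relative configuration shown) | O[C@H]1[C@@H](c2cc(CC=C(C)C)c(OC)cc2O[Si](C(C)C)(C(C)C)C(C)C)COc2cc(OCOC)cc(OCOC)c12
F10 | step 9 | (3S,4S)-3-{4-methoxy-5-(3-methylbut-2-en-1-yl)-2-[(triisopropylsilyl)oxy]phenyl}-5,7-bis(methoxymethoxy)-3,4-dihydro-2H-chromen-4-yl (2S)-2-acetoxy-2-phenylacetate | CC(=O)O[C@H](C(=O)O[C@H]1[C@@H](c2cc(CC=C(C)C)c(OC)cc2O[Si](C(C)C)(C(C)C)C(C)C)COc2cc(OCOC)cc(OCOC)c12)c1ccccc1
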